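The two carbon substituents of ring B are cut together: the C6–propyl and C1–carboxyl bonds lie on adjacent ring carbons, with the C2 oxygen next to C1. The complete depside is therefore assembled first. Ring B is a 2-iodoaryl 4-chlorobenzenesulfonate (iodine on C1, sulfonate on C6, benzyl ether on C2) derived from phloroglucinol monobenzyl ether. Ring A is a bis(benzyl ether) whose ketone is masked as a dioxolane. In one flask, magnesium–iodine exchange and sulfonate loss give the C1–C6 aryne, propylmagnesium chloride adds at C6 and carbon dioxide captures the C1 arylmagnesium. Acetal hydrolysis and hydrogenolysis then release the target.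

Key step: step 8

Remark on the chemistry: the target has no stereocentre, so configuration needs no control; ring B is numbered as in the target acid (C1 carboxyl, C2 hydroxyl, C4 ester oxygen, C6 propyl).

Step 1
Reactants: 1 methyl 2,4-dihydroxy-6-methylbenzoate
Product: 2 methyl 2,4-bis(benzyloxy)-6-methylbenzoate
Conditions: BnBr (2.5 equiv), K2CO3, DMF, 60 °C
Reagents that add atoms: benzyl bromide, BrCc1ccccc1
Why: Williamson etherification with excess benzyl bromide in warm DMF should alkylate both phenols, including the hydrogen-bonded C2 hydroxyl, and leave the methyl ester untouched.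

Step 2
Reactants: 2 methyl 2,4-bis(benzyloxy)-6-methylbenzoate; 3 N-methoxy-N-methylbutanamide
Product: 5 methyl 2,4-bis(benzyloxy)-6-(2-oxopentyl)benzoate, via benzylic lithium reagent 4 (not isolated)
Conditions: LiN(iPr)2 (2.2 equiv), THF, −78 °C; 3 (1.2 equiv), −78 → −40 °C; AcOH, −78 °C
Reagents that add atoms: none
Why: Lateral lithiation of the ortho-toluate followed by acylation with an N-methoxy-N-methylamide should stop at the ketone because the chelated tetrahedral adduct survives until the cold acetic acid quench, the second equivalent of base absorbing the acidic benzylic ketone.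

Step 3
Reactants: 5 methyl 2,4-bis(benzyloxy)-6-(2-oxopentyl)benzoate
Product: 6 methyl 2,4-bis(benzyloxy)-6-[(2-propyl-1,3-dioxolan-2-yl)methyl]benzoate
Conditions: TMSOCH2CH2OTMS (1.5 equiv), TMSOTf (5 mol%), CH2Cl2, −78 → −20 °C; pyridine quench
Reagents that add atoms: 1,2-bis(trimethylsilyloxy)ethane, C[Si](C)(C)OCCO[Si](C)(C)C
Why: Aprotic silyl-transfer acetalisation at low temperature, driven by formation of hexamethyldisiloxane, should give the dioxolane without the hot protic acid that would close the keto ester to an isocoumarin.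

Step 4
Reactants: 6 methyl 2,4-bis(benzyloxy)-6-[(2-propyl-1,3-dioxolan-2-yl)methyl]benzoate
Product: 7 2,4-bis(benzyloxy)-6-[(2-propyl-1,3-dioxolan-2-yl)methyl]benzoic acid
Conditions: KOH, DMSO/H2O, 90 °C; then cold dilute HCl to pH 4, rapid extraction
Reagents that add atoms: potassium hydroxide, [K+].[OH-]
Why: Saponification of the doubly ortho-substituted ester needs forcing base, which the dioxolane and benzyl ethers tolerate, and a brief cold acidification to pH 4 should free the acid without opening the ketal.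

Step 5
Reactants: 8 5-(benzyloxy)benzene-1,3-diol
Product: 9 5-(benzyloxy)-4-iodobenzene-1,3-diol
Conditions: N-iodosuccinimide (1.0 equiv), MeCN, −30 → 0 °C; chromatographic removal of any 2-iodo isomer
Reagents that add atoms: N-iodosuccinimide, O=C1CCC(=O)N1I
Why: Electrophilic aromatic iodination under non-basic conditions should favour C4, which is para to one hydroxyl, ortho to the other and to the benzyl ether, and counted twice by symmetry, while one equivalent of reagent in the cold limits di-iodination.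

Step 6
Reactants: 7 2,4-bis(benzyloxy)-6-[(2-propyl-1,3-dioxolan-2-yl)methyl]benzoic acid; 9 5-(benzyloxy)-4-iodobenzene-1,3-diol
Product: 11 3-(benzyloxy)-5-hydroxy-4-iodophenyl 2,4-bis(benzyloxy)-6-[(2-propyl-1,3-dioxolan-2-yl)methyl]benzoate, via ring A acid chloride 10 (not isolated)
Conditions: 1-chloro-N,N,2-trimethylprop-1-en-1-amine (1.1 equiv), CH2Cl2, 0 °C → rt; then 9 (1.3 equiv), Et3N, DMAP (0.2 equiv), CH2Cl2, −20 °C → rt
Reagents that add atoms: none
Why: Neutral α-chloroenamine activation gives the acid chloride without HCl, so the dioxolane should survive, and DMAP-catalysed O-acylation by this doubly ortho-substituted aroyl chloride should go to the hydroxyl para to iodine because the other is shielded by iodine, as in the selective functionalisation of the remote hydroxyl of 4-haloresorcinols.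

Step 7
Reactants: 11 3-(benzyloxy)-5-hydroxy-4-iodophenyl 2,4-bis(benzyloxy)-6-[(2-propyl-1,3-dioxolan-2-yl)methyl]benzoate; 12 4-chlorobenzenesulfonyl chloride
Product: 13 3-(benzyloxy)-5-({2,4-bis(benzyloxy)-6-[(2-propyl-1,3-dioxolan-2-yl)methyl]benzoyl}oxy)-2-iodophenyl 4-chlorobenzenesulfonate
Conditions: 12 (1.2 equiv), Et3N, DMAP (cat.), CH2Cl2, 0 °C → rt
Reagents that add atoms: none
Why: O-Sulfonylation of the one remaining, acidic ortho-iodophenol needs no selectivity, and the hindered aryl ester and the ketal are stable to the amine base.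

Step 8
Reactants: 13 3-(benzyloxy)-5-({2,4-bis(benzyloxy)-6-[(2-propyl-1,3-dioxolan-2-yl)methyl]benzoyl}oxy)-2-iodophenyl 4-chlorobenzenesulfonate; 14 propylmagnesium chloride; 15 carbon dioxide
Product: 19 2-(benzyloxy)-4-({2,4-bis(benzyloxy)-6-[(2-propyl-1,3-dioxolan-2-yl)methyl]benzoyl}oxy)-6-propylbenzoic acid, via 2-magnesiated aryl sulfonate 16 (not isolated), via ring B aryne 17 (not isolated), via C1 arylmagnesium chloride 18 (not isolated)
Conditions: iPrMgCl (1.05 equiv), THF, −78 °C; 14 (3 equiv), −78 → 0 °C; 15 (dry gas), −40 °C → rt; cold aq. citric acid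
Reagents that add atoms: none
Why: Iodine–magnesium exchange at the iodide flanked by two oxygens is fast at −78 °C and should outrun attack on the shielded aryl ester; on warming, arylmagnesium 16 expels 4-chlorobenzenesulfonate to give the C1–C6 aryne 17. Propylmagnesium chloride then adds across the strained triple bond (aryne carbomagnesiation) and the new arylmagnesium 18 is carboxylated by CO2; the closest known chemistry is aryne generation from 2-iodoaryl arenesulfonates, organomagnesium addition to 3-alkoxyarynes and electrophilic quench of the adduct. No ring is closed and no stereocentre is formed. The selectivity needed is regiochemical: the C2 benzyloxy group polarises the aryne so that the nucleophile enters at the remote carbon C6 and magnesium ends up on C1, where it is stabilised inductively and by chelation to the ether oxygen. Chemoselectivity rests on the doubly ortho-substituted ring A benzoate resisting Grignard addition at or below 0 °C, on the base-stable dioxolane, and on using a single equivalent of iPrMgCl so that isopropyl transfer to the aryne cannot compete.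

Step 9
Reactants: 19 2-(benzyloxy)-4-({2,4-bis(benzyloxy)-6-[(2-propyl-1,3-dioxolan-2-yl)methyl]benzoyl}oxy)-6-propylbenzoic acid
Product: 20 2-(benzyloxy)-4-{[2,4-bis(benzyloxy)-6-(2-oxopentyl)benzoyl]oxy}-6-propylbenzoic acid
Conditions: 2 M aq. HCl/THF (1:4), rt
Reagents that add atoms: water, O
Why: Acid-catalysed acetal hydrolysis in dilute acid at room temperature should unmask the ketone while the aryl ester, the benzyl ethers and the ortho-alkoxybenzoic acid stay intact.

Step 10
Reactants: 20 2-(benzyloxy)-4-{[2,4-bis(benzyloxy)-6-(2-oxopentyl)benzoyl]oxy}-6-propylbenzoic acid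
Product: 21 4-{[2,4-dihydroxy-6-(2-oxopentyl)benzoyl]oxy}-2-hydroxy-6-propylbenzoic acid
Conditions: H2 (1 atm), 10% Pd/C, EtOAc, rt
Reagents that add atoms: none
Why: Hydrogenolysis of the three aryl benzyl ethers over Pd/C under neutral conditions should leave the dialkyl ketone, the aryl ester and the carboxylic acid untouched, so the target is obtained after filtration and evaporation.

Compound list
1 | methyl 2,4-dihydroxy-6-methylbenzoate | COC(=O)c1c(C)cc(O)cc1O | starting material
2 | methyl 2,4-bis(benzyloxy)-6-methylbenzoate | COC(=O)c1c(C)cc(OCc2ccccc2)cc1OCc1ccccc1 | intermediate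
3 | N-methoxy-N-methylbutanamide | CCCC(=O)N(C)OC | starting material
4 | methyl 2,4-bis(benzyloxy)-6-(lithiomethyl)benzoate, benzylic lithium reagent formed in the flask | [Li]Cc1cc(OCc2ccccc2)cc(OCc2ccccc2)c1C(=O)OC | intermediate
5 | methyl 2,4-bis(benzyloxy)-6-(2-oxopentyl)benzoate | CCCC(=O)Cc1cc(OCc2ccccc2)cc(OCc2ccccc2)c1C(=O)OC | intermediate
6 | methyl 2,4-bis(benzyloxy)-6-[(2-propyl-1,3-dioxolan-2-yl)methyl]benzoate | CCCC1(Cc2cc(OCc3ccccc3)cc(OCc3ccccc3)c2C(=O)OC)OCCO1 | intermediate
7 | 2,4-bis(benzyloxy)-6-[(2-propyl-1,3-dioxolan-2-yl)methyl]benzoic acid | CCCC1(Cc2cc(OCc3ccccc3)cc(OCc3ccccc3)c2C(=O)O)OCCO1 | intermediate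
8 | 5-(benzyloxy)benzene-1,3-diol | Oc1cc(O)cc(OCc2ccccc2)c1 | starting material
9 | 5-(benzyloxy)-4-iodobenzene-1,3-diol | Oc1cc(O)c(I)c(OCc2ccccc2)c1 | intermediate
10 | 2,4-bis(benzyloxy)-6-[(2-propyl-1,3-dioxolan-2-yl)methyl]benzoyl chloride, formed in the flask | CCCC1(Cc2cc(OCc3ccccc3)cc(OCc3ccccc3)c2C(=O)Cl)OCCO1 | intermediate
11 | 3-(benzyloxy)-5-hydroxy-4-iodophenyl 2,4-bis(benzyloxy)-6-[(2-propyl-1,3-dioxolan-2-yl)methyl]benzoate | CCCC1(Cc2cc(OCc3ccccc3)cc(OCc3ccccc3)c2C(=O)Oc2cc(O)c(I)c(OCc3ccccc3)c2)OCCO1 | intermediate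
12 | 4-chlorobenzenesulfonyl chloride | O=S(=O)(Cl)c1ccc(Cl)cc1 | starting material
13 | 3-(benzyloxy)-5-({2,4-bis(benzyloxy)-6-[(2-propyl-1,3-dioxolan-2-yl)methyl]benzoyl}oxy)-2-iodophenyl 4-chlorobenzenesulfonate | CCCC1(Cc2cc(OCc3ccccc3)cc(OCc3ccccc3)c2C(=O)Oc2cc(OCc3ccccc3)c(I)c(OS(=O)(=O)c3ccc(Cl)cc3)c2)OCCO1 | intermediate
14 | propylmagnesium chloride | CCC[Mg]Cl | starting material
15 | carbon dioxide | O=C=O | starting material
16 | arylmagnesium chloride from iodine–magnesium exchange of 13 (magnesium on C1, sulfonate on C6), formed in the flask | CCCC1(Cc2cc(OCc3ccccc3)cc(OCc3ccccc3)c2C(=O)Oc2cc(OCc3ccccc3)c([Mg]Cl)c(OS(=O)(=O)c3ccc(Cl)cc3)c2)OCCO1 | intermediate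
17 | ring B C1–C6 aryne: 3-(benzyloxy)-5-(aroyloxy)benzyne carrying the ring A ester, formed in the flask | CCCC1(Cc2cc(OCc3ccccc3)cc(OCc3ccccc3)c2C(=O)OC2=CC#CC(OCc3ccccc3)=C2)OCCO1 | intermediate
18 | arylmagnesium chloride after propyl addition (propyl on C6, magnesium on C1), formed in the flask | CCCC1(Cc2cc(OCc3ccccc3)cc(OCc3ccccc3)c2C(=O)Oc2cc(OCc3ccccc3)c([Mg]Cl)c(CCC)c2)OCCO1 | intermediate
19 | 2-(benzyloxy)-4-({2,4-bis(benzyloxy)-6-[(2-propyl-1,3-dioxolan-2-yl)methyl]benzoyl}oxy)-6-propylbenzoic acid | CCCC1(Cc2cc(OCc3ccccc3)cc(OCc3ccccc3)c2C(=O)Oc2cc(OCc3ccccc3)c(C(=O)O)c(CCC)c2)OCCO1 | intermediate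
20 | 2-(benzyloxy)-4-{[2,4-bis(benzyloxy)-6-(2-oxopentyl)benzoyl]oxy}-6-propylbenzoic acid | CCCC(=O)Cc1cc(OCc2ccccc2)cc(OCc2ccccc2)c1C(=O)Oc1cc(OCc2ccccc2)c(C(=O)O)c(CCC)c1 | intermediate
21 | 4-{[2,4-dihydroxy-6-(2-oxopentyl)benzoyl]oxy}-2-hydroxy-6-propylbenzoic acid | CCCC(=O)Cc1cc(O)cc(O)c1C(=O)Oc1cc(O)c(C(=O)O)c(CCC)c1 | target

Total step count: 10. Longest linear sequence: 9 steps (steps 1–4, then 6–10, from compound 1).

Steps most likely to fail

Step 8. The Grignard reagents may add to the depside carbonyl or to sulfonate sulfur before the aryne forms. Sulfonate loss may be incomplete at a temperature the ester tolerates. The adduct may be protonated instead of carboxylated. The fallback sets out from acid 7 and returns to the route at target 21; it brings ring B in with both carbon substituents already in place. Commercial 5-propylbenzene-1,3-diol is carboxylated with MeOMgOCO2Me in DMF at 120 °C to 2,4-dihydroxy-6-propylbenzoic acid F1. Its carboxylate is benzylated (BnBr, KHCO3, DMF, rt) to benzyl 2,4-dihydroxy-6-propylbenzoate F2. Acid chloride 10, made from 7 as in step 6, acylates the C4 hydroxyl of F2 (Et3N, DMAP, CH2Cl2), the C2 hydroxyl being held in a hydrogen bond to the ester carbonyl. This gives benzyl 4-({2,4-bis(benzyloxy)-6-[(2-propyl-1,3-dioxolan-2-yl)methyl]benzoyl}oxy)-2-hydroxy-6-propylbenzoate F3. Dilute HCl in THF opens the dioxolane to benzyl 4-{[2,4-bis(benzyloxy)-6-(2-oxopentyl)benzoyl]oxy}-2-hydroxy-6-propylbenzoate F4. Hydrogenolysis over Pd/C removes the two benzyl ethers and the benzyl ester and gives 21.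

Step 5. Iodination may take place between the two hydroxyls or twice, giving regioisomers that are hard to separate. The fallback sets out from diol 8 and returns at precursor 13, bypassing steps 6 and 7. Diol 8 is monosilylated (iPr3SiCl 1 equiv, imidazole, DMF) to 3-(benzyloxy)-5-[(triisopropylsilyl)oxy]phenol F5. The bulky silyl ether shields both of its ortho positions, so N-iodosuccinimide should iodinate the one remaining activated site, between the hydroxyl and the benzyl ether, giving 3-(benzyloxy)-2-iodo-5-[(triisopropylsilyl)oxy]phenol F6. Sulfonylation with 12 (Et3N, DMAP) gives 3-(benzyloxy)-2-iodo-5-[(triisopropylsilyl)oxy]phenyl 4-chlorobenzenesulfonate F7. Bu4NF buffered with AcOH at 0 °C removes the silyl group to give 3-(benzyloxy)-5-hydroxy-2-iodophenyl 4-chlorobenzenesulfonate F8. Its single hydroxyl is acylated by 10 (Et3N, DMAP) to give 13.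

Step 6. Acyl transfer may go to the hydroxyl next to iodine or to both hydroxyls. The fallback inverts the order; it sets out from diol 8 with acid chloride 10 (from 7) and returns at ester 11. An excess of symmetrical 8 is monoacylated by 10 (Et3N, DMAP, CH2Cl2), where no choice between hydroxyls exists, to give 3-(benzyloxy)-5-hydroxyphenyl 2,4-bis(benzyloxy)-6-[(2-propyl-1,3-dioxolan-2-yl)methyl]benzoate F9. F9 is then iodinated ortho to its free hydroxyl (I2, NaHCO3, THF/H2O, 0 °C) at the position next to the benzyl ether to give 11; the other two open positions are flanked and deactivated by the bulky aroyloxy group.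

Further compounds
F1 | step 8 | 2,4-dihydroxy-6-propylbenzoic acid | CCCc1cc(O)cc(O)c1C(=O)O
F2 | step 8 | benzyl 2,4-dihydroxy-6-propylbenzoate | CCCc1cc(O)cc(O)c1C(=O)OCc1ccccc1
F3 | step 8 | benzyl 4-({2,4-bis(benzyloxy)-6-[(2-propyl-1,3-dioxolan-2-yl)methyl]benzoyl}oxy)-2-hydroxy-6-propylbenzoate | CCCC1(Cc2cc(OCc3ccccc3)cc(OCc3ccccc3)c2C(=O)Oc2cc(O)c(C(=O)OCc3ccccc3)c(CCC)c2)OCCO1
F4 | step 8 | benzyl 4-{[2,4-bis(benzyloxy)-6-(2-oxopentyl)benzoyl]oxy}-2-hydroxy-6-propylbenzoate | CCCC(=O)Cc1cc(OCc2ccccc2)cc(OCc2ccccc2)c1C(=O)Oc1cc(O)c(C(=O)OCc2ccccc2)c(CCC)c1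
F5 | step 5 | 3-(benzyloxy)-5-[(triisopropylsilyl)oxy]phenol | Oc1cc(OCc2ccccc2)cc(O[Si](C(C)C)(C(C)C)C(C)C)c1
F6 | step 5 | 3-(benzyloxy)-2-iodo-5-[(triisopropylsilyl)oxy]phenol | Oc1cc(O[Si](C(C)C)(C(C)C)C(C)C)cc(OCc2ccccc2)c1I
F7 | step 5 | 3-(benzyloxy)-2-iodo-5-[(triisopropylsilyl)oxy]phenyl 4-chlorobenzenesulfonate | Clc1ccc(cc1)S(=O)(=O)Oc1cc(O[Si](C(C)C)(C(C)C)C(C)C)cc(OCc2ccccc2)c1I
F8 | step 5 | 3-(benzyloxy)-5-hydroxy-2-iodophenyl 4-chlorobenzenesulfonate | Clc1ccc(cc1)S(=O)(=O)Oc1cc(O)cc(OCc2ccccc2)c1I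
F9 | step 6 | 3-(benzyloxy)-5-hydroxyphenyl 2,4-bis(benzyloxy)-6-[(2-propyl-1,3-dioxolan-2-yl)methyl]benzoate | CCCC1(Cc2cc(OCc3ccccc3)cc(OCc3ccccc3)c2C(=O)Oc2cc(O)cc(OCc3ccccc3)c2)OCCO1
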